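The route rests on cutting ring C of unit 1 (the 4-hydroxyphenyl flavan) at O1–C2 and C3–C4. The key step rebuilds that ring by an oxa-Diels–Alder reaction: the ortho-quinone methide O1=C8a–C4a=C4, unmasked from a benzhydrol, adds a Z-styryl acetate. This sets the C2 aryl group, O3 and the C4–C8 bond to unit 3 all-cis on ring C in one operation. Because O5 is benzylated and O1 is free, unit 2 is forced onto C6. The precursor is the benzylated ortho-hydroxybenzhydrol whose carbinol carbon (future C4) joins the ring A phenol, already carrying 4α-linked unit 2, to C8 of the 4β→6 dimer of units 3 and 4.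

Key step: step 17

Remark (descriptors): in every unit the C2 aryl group and O3 are α and cis (2R,3R, as in (−)-epicatechin); a 4α bond is cis and a 4β bond trans to O3. Unit 2 is 4α-linked, unit 3 is 4β-linked, and unit 1 is all-cis.

Remark (precursor design): compounds 16–19 and 23–25 carry one bromine at C8 of unit 4. It forces the dimer of units 3 and 4 to form through C6, leaves iodine at C8 of unit 3 as the only site that is lithiated, is a spectator in the key step and leaves in the final hydrogenolysis. The oxygen that becomes O1 is kept apart from O5 and O7 as a silyl ether from the start.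

Remark (sense of induction): the phosphoric acid enantiomer used is the one that leaves open the methide face that leads to the ring C configuration of the target; a model run shows which one this is.

Step 1
Reactants: 1 (−)-epicatechin
Product: 2 tetra-O-benzyl epicatechin (benzyl ethers at O5, O7, O3', O4'; 3-OH free; 2R,3R)
Conditions: BnBr (4.4 equiv), K2CO3, DMF, 0 °C to rt
Reagents that add atoms: benzyl bromide, BrCc1ccccc1
Why: Williamson etherification with carbonate as base should benzylate only the four phenols, since the secondary alcohol is not deprotonated, and should leave both stereocentres untouched.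

Step 2
Reactants: 2 tetra-O-benzyl epicatechin
Product: 3 penta-O-benzyl epicatechin (2R,3R)
Conditions: NaH, BnBr, DMF, 0 °C to rt
Reagents that add atoms: benzyl bromide, BrCc1ccccc1
Why: Williamson etherification of the C3 alkoxide should be clean because, with all phenols capped, no quinone-methide pathway for C2 epimerisation is open under base.

Step 3
Reactants: 3 penta-O-benzyl epicatechin
Product: 4 penta-O-benzyl epicatechin-4β-ol (4-OH trans to the 3-benzyloxy group)
Conditions: DDQ, H2O, CH2Cl2, rt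
Reagents that add atoms: water, O
Why: DDQ benzylic oxidation removes hydride from C4, which is activated by O1, O5 and O7, and water should capture the cationic centre anti to the 3-benzyloxy group; the C4 configuration is of no consequence because step 4 oxidises this centre.

Step 4
Reactants: 4 penta-O-benzyl epicatechin-4β-ol
Product: 5 penta-O-benzyl 4-oxo-epicatechin, (2R,3S)-3,5,7-tris(benzyloxy)-2-[3,4-bis(benzyloxy)phenyl]chroman-4-one (2,3-cis)
Conditions: (n-C3H7)4N[RuO4] (5 mol%), N-methylmorpholine N-oxide, 4 Å MS, CH2Cl2, rt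
Reagents that add atoms: none
Why: Ley–Griffith oxidation should convert the benzylic alcohol into the aryl ketone under neutral conditions that do not epimerise the α-benzyloxy centre C3.

Step 5
Reactants: 6 3,5-bis(benzyloxy)phenol
Product: 7 [3,5-bis(benzyloxy)phenoxy]triisopropylsilane
Conditions: i-Pr3SiCl, imidazole, DMF, rt
Reagents that add atoms: chlorotriisopropylsilane, CC(C)[Si](Cl)(C(C)C)C(C)C
Why: Imidazole-promoted silylation masks the oxygen that must later be free O1 of unit 1 with a bulky group that does not direct the metalation of step 6.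

Step 6
Reactants: 7 [3,5-bis(benzyloxy)phenoxy]triisopropylsilane; 5 penta-O-benzyl 4-oxo-epicatechin
Product: 9 tertiary alcohol (penta-O-benzyl epicatechin carrying at C4 a hydroxyl group and a 2,6-bis(benzyloxy)-4-(triisopropylsilyloxy)phenyl group; aryl β and OH α expected), via aryllithium 8 (not isolated)
Conditions: 7 (2 equiv), n-BuLi (1.9 equiv), THF, 0 °C to rt; then 5, −78 °C to 0 °C; aq. NH4Cl
Reagents that add atoms: none
Why: Directed ortho-metalation should remove the proton flanked by the two coordinating benzyloxy groups (the silyloxy group neither coordinates nor acidifies), and the aryllithium should add 1,2 to the ketone anti to the 3-benzyloxy group; the carbinol configuration does not matter because C4 is ionised in step 7.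

Step 7
Reactants: 9 tertiary alcohol
Product: 10 silyl-protected adduct of unit 2 (penta-O-benzyl epicatechin carrying the 2,6-bis(benzyloxy)-4-(triisopropylsilyloxy)phenyl group 4α, all-cis at C2, C3, C4)
Conditions: n-Bu3SnH, CF3CO2H, CH2Cl2, 0 °C
Reagents that add atoms: none
Why: In this ionic hydrogenation the acid ionises the doubly benzylic tertiary alcohol and the hydride donor should attack the planar C4 centre from the β face, opposite the cis 2-aryl and 3-benzyloxy groups, which places the new aryl group α (3,4-cis) as unit 2 requires.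

Step 8
Reactants: 10 silyl-protected adduct of unit 2
Product: 11 phenol, 4-(penta-O-benzyl-epicatechin-4α-yl)-3,5-bis(benzyloxy)phenol
Conditions: Bu4NF, THF, 0 °C; aq. NH4Cl
Reagents that add atoms: none
Why: Fluoride-induced cleavage of the aryl silyl ether should free only the future O1, the benzyl ethers and all stereocentres being inert to fluoride.

Step 9
Reactants: 11 phenol
Product: 12 salicylaldehyde, 2-hydroxy-4,6-bis(benzyloxy)-5-(penta-O-benzyl-epicatechin-4α-yl)benzaldehyde
Conditions: MgCl2, Et3N, (CH2O)n, THF, reflux; dilute aq. HCl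
Reagents that add atoms: paraformaldehyde (formaldehyde), C=O
Why: Casnati–Skattebøl ortho-formylation delivers formaldehyde through magnesium chelation only to a position ortho to the phenol (a second formaldehyde acts as oxidant), and since the two ortho positions are interchanged by rotation about the aryl–C4 bond a single aldehyde should result.

Step 10
Reactants: 3 penta-O-benzyl epicatechin
Product: 13 8-bromo-penta-O-benzyl epicatechin
Conditions: NBS, CH2Cl2, −78 °C to 0 °C
Reagents that add atoms: N-bromosuccinimide, BrN1C(=O)CCC1=O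
Why: Electrophilic aromatic bromination of the phloroglucinol-type ring A should go to C8, which lies between O1 and O7 and is less shielded than C6 between two benzyloxy groups.

Step 11
Reactants: 3 penta-O-benzyl epicatechin
Product: 14 8-iodo-penta-O-benzyl epicatechin
Conditions: NIS, DMF, 0 °C to rt, dark
Reagents that add atoms: N-iodosuccinimide, IN1C(=O)CCC1=O
Why: Electrophilic aromatic iodination should follow the same C8 preference as the bromination of step 10 and installs the halogen that is later exchanged selectively.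

Step 12
Reactants: 14 8-iodo-penta-O-benzyl epicatechin
Product: 15 8-iodo-4β-(2-ethoxyethoxy)-penta-O-benzyl epicatechin
Conditions: DDQ, 2-ethoxyethanol, CH2Cl2, rt
Reagents that add atoms: 2-ethoxyethanol, CCOCCO
Why: DDQ benzylic oxidation at C4 followed by capture with the alcohol anti to the 3-benzyloxy group should give the 4β ether, a leaving group that a silyl triflate can ionise.

Step 13
Reactants: 15 8-iodo-4β-(2-ethoxyethoxy)-penta-O-benzyl epicatechin; 13 8-bromo-penta-O-benzyl epicatechin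
Product: 16 dimer, 8-iodo-penta-O-benzyl-epicatechin-(4β→6)-8-bromo-penta-O-benzyl-epicatechin (units 3 and 4)
Conditions: 13 (3 equiv), Me3SiOSO2CF3 (0.3 equiv), CH2Cl2, −78 °C to −40 °C; Et3N quench
Reagents that add atoms: none
Why: In this Friedel–Crafts-type interflavan coupling the silyl triflate ionises the C4 ether, and C6 of 13 (its only free activated carbon, C8 being brominated) should attack the C4 centre on the β face, anti to the 3-benzyloxy and 2-aryl groups, giving the 3,4-trans (4β) bond, while the iodine of 15 damps self-condensation.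

Step 14
Reactants: 16 dimer of units 3 and 4; 12 salicylaldehyde
Product: 19 ortho-hydroxybenzhydrol (both carbinol epimers; carbinol carbon between C8 of unit 3 and the ring A phenol that carries unit 2; bromine at C8 of unit 4), via aryllithium 17 (not isolated), via sodium phenoxide 18 (not isolated)
Conditions: 16 (1.1 equiv), n-BuLi (1.1 equiv), THF, −78 °C, 10 min; 12 with NaH (1.0 equiv), THF, 0 °C, cannulated in at −78 °C, then to −20 °C; aq. NH4Cl; Et3N-deactivated silica
Reagents that add atoms: none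
Why: Iodine–lithium exchange is far faster than bromine–lithium exchange at −78 °C, so only C8 of unit 3 should be metalated, and the aryllithium then adds 1,2 to the aldehyde of the pre-formed phenoxide without being spent on the OH group; the new carbinol centre may form as both epimers because it becomes trigonal in step 17.

Step 15
Reactants: 20 4-(benzyloxy)benzaldehyde
Product: 21 1-(benzyloxy)-4-ethynylbenzene
Conditions: dimethyl (1-diazo-2-oxopropyl)phosphonate, K2CO3, MeOH/THF, 0 °C to rt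
Reagents that add atoms: dimethyl (1-diazo-2-oxopropyl)phosphonate, COP(=O)(OC)C(=[N+]=[N-])C(C)=O
Why: Ohira–Bestmann alkynylation (Seyferth–Gilbert homologation) should convert the non-enolisable aryl aldehyde into the terminal alkyne under mild base.

Step 16
Reactants: 21 1-(benzyloxy)-4-ethynylbenzene
Product: 22 (Z)-2-[4-(benzyloxy)phenyl]ethenyl acetate
Conditions: AcOH (1.5 equiv), Ru(η3-CH2C(CH3)CH2)2(Ph2P(CH2)4PPh2) (5 mol%), toluene, 65 °C
Reagents that add atoms: acetic acid, CC(=O)O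
Why: Ruthenium-catalysed anti-Markovnikov addition of a carboxylic acid to a terminal alkyne proceeds through a vinylidene complex, and carboxylate attack on the vinylidene carbon followed by protonolysis should deliver the Z-enol ester.

Step 17
Reactants: 19 ortho-hydroxybenzhydrol; 22 (Z)-2-[4-(benzyloxy)phenyl]ethenyl acetate
Product: 24 octadeca-O-benzyl tetramer with unit 1 as its 3-O-acetate (ring C of unit 1 all-cis: 2α-aryl, 3α-acetoxy, 4α bond to C8 of unit 3; bromine at C8 of unit 4), via ortho-quinone methide 23 (not isolated)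
Conditions: 22 (3 equiv), 3,3'-bis(2,4,6-triisopropylphenyl)-1,1'-binaphthyl-2,2'-diyl hydrogen phosphate (10 mol%, the enantiomer that gives 24), 4 Å MS, CH2Cl2, 0 °C to rt
Reagents that add atoms: none
Why: The phosphoric acid ionises the doubly benzylic carbinol of 19 and takes the phenol proton, giving the (E)-ortho-quinone methide 23 (1-oxadiene O1=C8a–C4a=C4) hydrogen-bonded to the chiral phosphate. The Z-enol acetate 22 then engages this heterodiene in an inverse-electron-demand oxa-Diels–Alder reaction in which C3–C4 bonding runs ahead of O1–C2 bonding: the acetoxy-substituted alkene carbon attacks the methide carbon and the positive charge developing at the 4-benzyloxybenzylic carbon is quenched by O1. The nearest established reaction class is the asymmetric [4+2] annulation of ortho-quinone methides, formed in situ from 2-hydroxybenzhydrols under chiral phosphoric acid catalysis, with styrenes and enol-type alkenes, which yields cis-2,4-diarylchromans. Ring C of unit 1 is closed by this intermolecular [4+2] cycloaddition, which forms O1–C2 and C3–C4 together. C2 and C3 should be cis because the Z geometry of 22 is carried over suprafacially, C4 should be cis to both because the aryl and acetoxy groups lie endo to the E-configured methide, and the absolute sense of all three follows from the methide face left open by the bound phosphate, not from the remote flavan centres. The step needs O1 (not O5) as the diene oxygen and C3 (not C2) as the acetoxy carbon: the benzyl ether on O5 secures the first and thereby fixes unit 2 on C6, and the cation-stabilising 4-benzyloxyphenyl group secures the second.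

Step 18
Reactants: 24 octadeca-O-benzyl tetramer 3-O-acetate
Product: 25 octadeca-O-benzyl tetramer with free 3-OH on unit 1 (bromine at C8 of unit 4)
Conditions: K2CO3 (0.3 equiv), MeOH/THF, rt
Reagents that add atoms: none
Why: Base-catalysed transesterification with methanol should remove the acetate, the molecule holding no enolisable or base-labile stereocentre.

Step 19
Reactants: 25 octadeca-O-benzyl tetramer with free 3-OH
Product: 26 CNP0103636.2 (target)
Conditions: H2 (1 atm), Pd(OH)2/C, NaOAc (1.5 equiv), THF/MeOH/H2O, rt; filtration, lyophilisation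
Reagents that add atoms: none
Why: Catalytic hydrogenolysis should cleave all eighteen benzyl ethers and hydrodehalogenate the aryl bromide while the flavan C2–O1 bonds and the interflavan C–C bonds persist, the acetate buffering the hydrogen bromide so that the acid-labile interflavan bonds are not put at risk.

Compound list
1 | (−)-epicatechin, (2R,3R)-2-(3,4-dihydroxyphenyl)chromane-3,5,7-triol | O[C@@H]1Cc2c(O)cc(O)cc2O[C@@H]1c1ccc(O)c(O)c1 | starting material
2 | tetra-O-benzyl epicatechin, (2R,3R)-5,7-bis(benzyloxy)-2-[3,4-bis(benzyloxy)phenyl]chroman-3-ol | O[C@@H]1Cc2c(OCc9ccccc9)cc(OCc9ccccc9)cc2O[C@@H]1c1ccc(OCc9ccccc9)c(OCc9ccccc9)c1 | intermediate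
3 | penta-O-benzyl epicatechin, (2R,3R)-3,5,7-tris(benzyloxy)-2-[3,4-bis(benzyloxy)phenyl]chromane | c9ccccc9CO[C@@H]1Cc2c(OCc9ccccc9)cc(OCc9ccccc9)cc2O[C@@H]1c1ccc(OCc9ccccc9)c(OCc9ccccc9)c1 | intermediate
4 | penta-O-benzyl epicatechin-4β-ol (4-OH trans to 3-OBn) | c9ccccc9CO[C@@H]1[C@@H](O)c2c(OCc9ccccc9)cc(OCc9ccccc9)cc2O[C@@H]1c1ccc(OCc9ccccc9)c(OCc9ccccc9)c1 | intermediate
5 | penta-O-benzyl 4-oxo-epicatechin, (2R,3S)-3,5,7-tris(benzyloxy)-2-[3,4-bis(benzyloxy)phenyl]chroman-4-one | c9ccccc9CO[C@@H]1C(=O)c2c(OCc9ccccc9)cc(OCc9ccccc9)cc2O[C@@H]1c1ccc(OCc9ccccc9)c(OCc9ccccc9)c1 | intermediate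
6 | 3,5-bis(benzyloxy)phenol | Oc1cc(OCc2ccccc2)cc(OCc2ccccc2)c1 | starting material
7 | [3,5-bis(benzyloxy)phenoxy]triisopropylsilane | CC(C)[Si](C(C)C)(C(C)C)Oc1cc(OCc2ccccc2)cc(OCc2ccccc2)c1 | intermediate
8 | 2,6-bis(benzyloxy)-4-(triisopropylsilyloxy)phenyllithium | [Li]c1c(OCc2ccccc2)cc(O[Si](C(C)C)(C(C)C)C(C)C)cc1OCc1ccccc1 | intermediate
9 | tertiary alcohol: penta-O-benzyl epicatechin with 4α-OH and 4β-[2,6-bis(benzyloxy)-4-(triisopropylsilyloxy)phenyl] | CC(C)[Si](C(C)C)(C(C)C)Oc1cc(OCc9ccccc9)c([C@@]4(O)c5c(OCc9ccccc9)cc(OCc9ccccc9)cc5O[C@H](c5ccc(OCc9ccccc9)c(OCc9ccccc9)c5)[C@@H]4OCc9ccccc9)c(OCc9ccccc9)c1 | intermediate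
10 | silyl-protected adduct of unit 2: 4α-[2,6-bis(benzyloxy)-4-(triisopropylsilyloxy)phenyl]-penta-O-benzyl epicatechin (2,3-cis-3,4-cis) | CC(C)[Si](C(C)C)(C(C)C)Oc1cc(OCc9ccccc9)c([C@@H]4c5c(OCc9ccccc9)cc(OCc9ccccc9)cc5O[C@H](c5ccc(OCc9ccccc9)c(OCc9ccccc9)c5)[C@@H]4OCc9ccccc9)c(OCc9ccccc9)c1 | intermediate
11 | phenol: 4-(penta-O-benzyl-epicatechin-4α-yl)-3,5-bis(benzyloxy)phenol | Oc1cc(OCc9ccccc9)c([C@@H]4c5c(OCc9ccccc9)cc(OCc9ccccc9)cc5O[C@H](c5ccc(OCc9ccccc9)c(OCc9ccccc9)c5)[C@@H]4OCc9ccccc9)c(OCc9ccccc9)c1 | intermediate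
12 | salicylaldehyde: 2-hydroxy-4,6-bis(benzyloxy)-5-(penta-O-benzyl-epicatechin-4α-yl)benzaldehyde | Oc3cc(OCc9ccccc9)c([C@@H]4c5c(OCc9ccccc9)cc(OCc9ccccc9)cc5O[C@H](c5ccc(OCc9ccccc9)c(OCc9ccccc9)c5)[C@@H]4OCc9ccccc9)c(OCc9ccccc9)c3C=O | intermediate
13 | 8-bromo-penta-O-benzyl epicatechin | c9ccccc9CO[C@@H]1Cc2c(OCc9ccccc9)cc(OCc9ccccc9)c(Br)c2O[C@@H]1c1ccc(OCc9ccccc9)c(OCc9ccccc9)c1 | intermediate
14 | 8-iodo-penta-O-benzyl epicatechin | c9ccccc9CO[C@@H]1Cc2c(OCc9ccccc9)cc(OCc9ccccc9)c(I)c2O[C@@H]1c1ccc(OCc9ccccc9)c(OCc9ccccc9)c1 | intermediate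
15 | 8-iodo-4β-(2-ethoxyethoxy)-penta-O-benzyl epicatechin | c9ccccc9CO[C@@H]1[C@@H](OCCOCC)c2c(OCc9ccccc9)cc(OCc9ccccc9)c(I)c2O[C@@H]1c1ccc(OCc9ccccc9)c(OCc9ccccc9)c1 | intermediate
16 | dimer of units 3 and 4: 8-iodo-penta-O-benzyl-epicatechin-(4β→6)-8-bromo-penta-O-benzyl-epicatechin | Ic3c(OCc9ccccc9)cc(OCc9ccccc9)c4c3O[C@H](c3ccc(OCc9ccccc9)c(OCc9ccccc9)c3)[C@H](OCc9ccccc9)[C@H]4c3c(OCc9ccccc9)c(Br)c4c(c3OCc9ccccc9)C[C@@H](OCc9ccccc9)[C@@H](c3ccc(OCc9ccccc9)c(OCc9ccccc9)c3)O4 | intermediate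
17 | aryllithium: dimer 16 with lithium in place of iodine at C8 of unit 3 | [Li]c3c(OCc9ccccc9)cc(OCc9ccccc9)c4c3O[C@H](c3ccc(OCc9ccccc9)c(OCc9ccccc9)c3)[C@H](OCc9ccccc9)[C@H]4c3c(OCc9ccccc9)c(Br)c4c(c3OCc9ccccc9)C[C@@H](OCc9ccccc9)[C@@H](c3ccc(OCc9ccccc9)c(OCc9ccccc9)c3)O4 | intermediate
18 | sodium phenoxide of salicylaldehyde 12 | [Na+].[O-]c3cc(OCc9ccccc9)c([C@@H]4c5c(OCc9ccccc9)cc(OCc9ccccc9)cc5O[C@H](c5ccc(OCc9ccccc9)c(OCc9ccccc9)c5)[C@@H]4OCc9ccccc9)c(OCc9ccccc9)c3C=O | intermediate
19 | ortho-hydroxybenzhydrol (carbinol epimers) joining the unit 2–phloroglucinol adduct to C8 of unit 3 of the dimer; Br at C8 of unit 4 | Oc3cc(OCc9ccccc9)c([C@@H]4c5c(OCc9ccccc9)cc(OCc9ccccc9)cc5O[C@H](c5ccc(OCc9ccccc9)c(OCc9ccccc9)c5)[C@@H]4OCc9ccccc9)c(OCc9ccccc9)c3C(O)c3c(OCc9ccccc9)cc(OCc9ccccc9)c4c3O[C@H](c3ccc(OCc9ccccc9)c(OCc9ccccc9)c3)[C@H](OCc9ccccc9)[C@H]4c3c(OCc9ccccc9)c(Br)c4c(c3OCc9ccccc9)C[C@@H](OCc9ccccc9)[C@@H](c3ccc(OCc9ccccc9)c(OCc9ccccc9)c3)O4 | intermediate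
20 | 4-(benzyloxy)benzaldehyde | O=Cc1ccc(OCc2ccccc2)cc1 | starting material
21 | 1-(benzyloxy)-4-ethynylbenzene | C#Cc1ccc(OCc2ccccc2)cc1 | intermediate
22 | (Z)-2-[4-(benzyloxy)phenyl]ethenyl acetate | CC(=O)O/C=C\c1ccc(OCc2ccccc2)cc1 | intermediate
23 | (E)-ortho-quinone methide from 19 (O1=C8a–C4a=C4 of unit 1; methide aryl group anti to the carbonyl) | O=C1C=C(OCc9ccccc9)C([C@@H]4c5c(OCc9ccccc9)cc(OCc9ccccc9)cc5O[C@H](c5ccc(OCc9ccccc9)c(OCc9ccccc9)c5)[C@@H]4OCc9ccccc9)=C(OCc9ccccc9)/C1=C\c3c(OCc9ccccc9)cc(OCc9ccccc9)c4c3O[C@H](c3ccc(OCc9ccccc9)c(OCc9ccccc9)c3)[C@H](OCc9ccccc9)[C@H]4c3c(OCc9ccccc9)c(Br)c4c(c3OCc9ccccc9)C[C@@H](OCc9ccccc9)[C@@H](c3ccc(OCc9ccccc9)c(OCc9ccccc9)c3)O4 | intermediate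
24 | octadeca-O-benzyl tetramer, unit 1 as 3-O-acetate (ring C all-cis; Br at C8 of unit 4) | c9ccccc9COc1ccc([C@H]2Oc3cc(OCc9ccccc9)c([C@@H]4c5c(OCc9ccccc9)cc(OCc9ccccc9)cc5O[C@H](c5ccc(OCc9ccccc9)c(OCc9ccccc9)c5)[C@@H]4OCc9ccccc9)c(OCc9ccccc9)c3[C@@H](c3c(OCc9ccccc9)cc(OCc9ccccc9)c4c3O[C@H](c3ccc(OCc9ccccc9)c(OCc9ccccc9)c3)[C@H](OCc9ccccc9)[C@H]4c3c(OCc9ccccc9)c(Br)c4c(c3OCc9ccccc9)C[C@@H](OCc9ccccc9)[C@@H](c3ccc(OCc9ccccc9)c(OCc9ccccc9)c3)O4)[C@H]2OC(C)=O)cc1 | intermediate
25 | octadeca-O-benzyl tetramer with free 3-OH on unit 1 (Br at C8 of unit 4) | c9ccccc9COc1ccc([C@H]2Oc3cc(OCc9ccccc9)c([C@@H]4c5c(OCc9ccccc9)cc(OCc9ccccc9)cc5O[C@H](c5ccc(OCc9ccccc9)c(OCc9ccccc9)c5)[C@@H]4OCc9ccccc9)c(OCc9ccccc9)c3[C@@H](c3c(OCc9ccccc9)cc(OCc9ccccc9)c4c3O[C@H](c3ccc(OCc9ccccc9)c(OCc9ccccc9)c3)[C@H](OCc9ccccc9)[C@H]4c3c(OCc9ccccc9)c(Br)c4c(c3OCc9ccccc9)C[C@@H](OCc9ccccc9)[C@@H](c3ccc(OCc9ccccc9)c(OCc9ccccc9)c3)O4)[C@H]2O)cc1 | intermediate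
26 | CNP0103636.2 | Oc1ccc([C@H]2Oc3cc(O)c([C@@H]4c5c(O)cc(O)cc5O[C@H](c5ccc(O)c(O)c5)[C@@H]4O)c(O)c3[C@@H](c3c(O)cc(O)c4c3O[C@H](c3ccc(O)c(O)c3)[C@H](O)[C@H]4c3c(O)cc4c(c3O)C[C@@H](O)[C@@H](c3ccc(O)c(O)c3)O4)[C@H]2O)cc1 | target

Total step count: 19. Longest linear sequence: 12 steps (steps 1, 2, 3, 4, 6, 7, 8, 9, 14, 17, 18, 19, from (−)-epicatechin).

Steps most likely to fail

Step 17. The methide 23 is stabilised by four donor oxygens and its exocyclic carbon is flanked by ortho substituents on both aryl partners. Capture by the weakly nucleophilic enol acetate may therefore be outrun by decay of the methide, or may proceed with poor endo and facial control. The fallback sets out from 19 and comes back at 25. Benzhydrol 19 is condensed with the more nucleophilic alkyne 21 under a catalytic Brønsted acid (diphenyl phosphate, CH2Cl2), in the known formal [4+2] reaction of ortho-quinone methides with arylalkynes, to give the 2,4-diaryl-4H-chromene F1; its C4 epimers are diastereomers and are separated. Hydroboration–oxidation (BH3·SMe2, then NaBO3) should add boron to C3 and hydrogen to C2 from the face opposite the C4 aryl group, giving the 2,3-trans-3,4-trans alcohol F2 with the C2 aryl group already cis to C4. Dess–Martin oxidation gives the flavan-3-one F3, and LiBH(s-Bu)3 at −78 °C should deliver hydride from the face opposite both aryl groups, inverting C3 to give 25.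

Step 14. Bond formation between the ortho,ortho'-disubstituted aryllithium 17 and the chelated, deactivated phenoxide-aldehyde 18 may be slow, which gives time for lithium–bromine scrambling onto unit 4 or protonation of 17. The fallback sets out from 16 and 11 and comes back at 19, so step 9 is not needed. The polarity is reversed: 17, generated as in step 14, is quenched with DMF, a small and fast electrophile, to give the 8-formyl dimer F4. Phenol 11 is converted with EtMgBr in toluene/CH2Cl2 into the bromomagnesium phenoxide F5, which adds F4 in the known ortho-specific hydroxyalkylation of magnesium phenoxides through a six-membered chelate (the two ortho positions of 11 are equivalent), giving 19.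

Step 13. Under the Lewis acid the electron-rich aryl iodide may lose or transfer iodine, or the C4 cation may be intercepted by ring A of a second molecule of 15 or 16 rather than by the less reactive brominated nucleophile 13, giving oligomers. The fallback sets out from 3 and comes back at 16. The iodine is introduced after the coupling: 3 is oxidised with DDQ and 2-ethoxyethanol to the halogen-free 4β-(2-ethoxyethoxy)-penta-O-benzyl epicatechin F6. This is added slowly to a large excess of 13 and Me3SiOSO2CF3 at −78 °C, so that each cation meets 13, giving the iodine-free 4β→6 dimer F7. NIS then iodinates C8 of unit 3 (ring A of unit 4 is fully substituted, and C8 is preferred to C6 as in step 11) to give 16.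

Further compounds
F1 | step 17 | 2,4-diaryl-4H-chromene: ring C of unit 1 with a C2=C3 double bond, C4 configured as in 24, Br at C8 of unit 4 | c9ccccc9COc1ccc(C2Oc3cc(OCc9ccccc9)c([C@@H]4c5c(OCc9ccccc9)cc(OCc9ccccc9)cc5O[C@H](c5ccc(OCc9ccccc9)c(OCc9ccccc9)c5)[C@@H]4OCc9ccccc9)c(OCc9ccccc9)c3[C@@H](c3c(OCc9ccccc9)cc(OCc9ccccc9)c4c3O[C@H](c3ccc(OCc9ccccc9)c(OCc9ccccc9)c3)[C@H](OCc9ccccc9)[C@H]4c3c(OCc9ccccc9)c(Br)c4c(c3OCc9ccccc9)C[C@@H](OCc9ccccc9)[C@@H](c3ccc(OCc9ccccc9)c(OCc9ccccc9)c3)O4)C=2)cc1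
F2 | step 17 | 2,3-trans-3,4-trans alcohol: C3 epimer of 25 (2α-aryl, 3β-OH, 4α-aryl) | c9ccccc9COc1ccc([C@H]2Oc3cc(OCc9ccccc9)c([C@@H]4c5c(OCc9ccccc9)cc(OCc9ccccc9)cc5O[C@H](c5ccc(OCc9ccccc9)c(OCc9ccccc9)c5)[C@@H]4OCc9ccccc9)c(OCc9ccccc9)c3[C@@H](c3c(OCc9ccccc9)cc(OCc9ccccc9)c4c3O[C@H](c3ccc(OCc9ccccc9)c(OCc9ccccc9)c3)[C@H](OCc9ccccc9)[C@H]4c3c(OCc9ccccc9)c(Br)c4c(c3OCc9ccccc9)C[C@@H](OCc9ccccc9)[C@@H](c3ccc(OCc9ccccc9)c(OCc9ccccc9)c3)O4)[C@@H]2O)cc1
F3 | step 17 | flavan-3-one of unit 1 (2α-aryl, 4α-aryl, C3 carbonyl) | c9ccccc9COc1ccc([C@H]2Oc3cc(OCc9ccccc9)c([C@@H]4c5c(OCc9ccccc9)cc(OCc9ccccc9)cc5O[C@H](c5ccc(OCc9ccccc9)c(OCc9ccccc9)c5)[C@@H]4OCc9ccccc9)c(OCc9ccccc9)c3[C@@H](c3c(OCc9ccccc9)cc(OCc9ccccc9)c4c3O[C@H](c3ccc(OCc9ccccc9)c(OCc9ccccc9)c3)[C@H](OCc9ccccc9)[C@H]4c3c(OCc9ccccc9)c(Br)c4c(c3OCc9ccccc9)C[C@@H](OCc9ccccc9)[C@@H](c3ccc(OCc9ccccc9)c(OCc9ccccc9)c3)O4)C2=O)cc1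
F4 | step 14 | 8-formyl dimer: dimer 16 with CHO in place of iodine at C8 of unit 3 | O=Cc3c(OCc9ccccc9)cc(OCc9ccccc9)c4c3O[C@H](c3ccc(OCc9ccccc9)c(OCc9ccccc9)c3)[C@H](OCc9ccccc9)[C@H]4c3c(OCc9ccccc9)c(Br)c4c(c3OCc9ccccc9)C[C@@H](OCc9ccccc9)[C@@H](c3ccc(OCc9ccccc9)c(OCc9ccccc9)c3)O4
F5 | step 14 | bromomagnesium phenoxide of phenol 11 | Br[Mg]Oc1cc(OCc9ccccc9)c([C@@H]4c5c(OCc9ccccc9)cc(OCc9ccccc9)cc5O[C@H](c5ccc(OCc9ccccc9)c(OCc9ccccc9)c5)[C@@H]4OCc9ccccc9)c(OCc9ccccc9)c1
F6 | step 13 | 4β-(2-ethoxyethoxy)-penta-O-benzyl epicatechin | c9ccccc9CO[C@@H]1[C@@H](OCCOCC)c2c(OCc9ccccc9)cc(OCc9ccccc9)cc2O[C@@H]1c1ccc(OCc9ccccc9)c(OCc9ccccc9)c1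
F7 | step 13 | iodine-free dimer: penta-O-benzyl-epicatechin-(4β→6)-8-bromo-penta-O-benzyl-epicatechin | c3c(OCc9ccccc9)cc(OCc9ccccc9)c4c3O[C@H](c3ccc(OCc9ccccc9)c(OCc9ccccc9)c3)[C@H](OCc9ccccc9)[C@H]4c3c(OCc9ccccc9)c(Br)c4c(c3OCc9ccccc9)C[C@@H](OCc9ccccc9)[C@@H](c3ccc(OCc9ccccc9)c(OCc9ccccc9)c3)O4
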